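In a one-step world a flask has a single clock and more catalyst only runs it faster, but here two steps share the catalyst and a third takes it away.

- Friday's: starting material 1.0 M; reagent 1.05 M; catalyst 1.8 mM; added ligand 4.4 mM; time 8.0 h
- Thursday's: starting material 1.0 M; reagent 1.05 M; catalyst 5.4 mM; added ligand 4.4 mM; time 8.0 h

    reagent + catalyst + intermediate → catalyst + product (k1 = 71 L² mol⁻² h⁻¹)
    catalyst + added ligand ⇌ idle complex (K2 = 5200 L mol⁻¹, k2 = 27 L mol⁻¹ h⁻¹)
    starting material + catalyst → catalyst + intermediate (k3 = 400 L mol⁻¹ h⁻¹)

- which of these there is most of at the end, counted by the starting material in it, Friday's (product / starting material / intermediate)
- which of these there is most of at the end, counted by the starting material in it, Thursday's (product / starting material / intermediate)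
- final amount of the leader among these, as a percentage of the starting material charged, in Friday's
- final amount of the leader among these, as a percentage of the starting material charged, in Thursday's

To whoever took over the bench: I left both flasks stirring, with the catalyst turning starting material into intermediate and, with the reagent, intermediate into product. Both steps ran through the catalyst, so it dropped out of their ratio. I therefore carried one number, the crossing ratio, which is the fraction of intermediate per fraction of starting material at which intermediate is made as fast as it is used, with the reagent at full charge: 5.37. Below it intermediate climbs, above it intermediate falls, and with part of the reagent gone the ratio is divided by that fraction.

How far past the crossing each flask got was a matter of clocks. In Friday's, the intermediate's pseudo-first-order half-life with the reagent, charges intact, was 5.2 h. In Friday's, the added ligand took catalyst away with a half-life of 5.83 h, a pace similar to that of the intermediate's clock, so catalyst would be lost while intermediate still waited to become product. Counting the ligand as undiminished, Friday's 8.0 h were worth 5.16 h of fresh catalyst, about one half-life, and part of that went on making the intermediate, so I expected intermediate ahead. In Thursday's the half-life was 1.72 h, far shorter than the run, so I expected product ahead.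

The forecast was intermediate at 62% for Friday's, which it said “stalls at the intermediate”, and product at 69% for Thursday's.

The flasks gave intermediate at 63.2% in Friday's and product at 68.9% in Thursday's, as forecast, so Friday's catalyst carried most of the material only halfway along the series. In Friday's, intermediate was made 6.17 times as fast as it was used at 0.991 h, faster, but at the end the made-to-used ratio was 0.263, slower, which is the crossing ratio, reagent-corrected, against the flask's contents: 0.262. The flask like Friday's with 0.0011 M of catalyst held 69.7% intermediate at the end, and the same reckoning put it at 0.924, just past its crossing.

The numbers of this flask come from no measurement.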